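- In this closed, stirred vessel, at constant volume and temperature, you watch electrophile and nucleophile make target, with free base and a protic impurity also present.

all flasks: electrophile 0.10 M
- alder: nucleophile 1.1 equiv; free base 0.47 equiv; protic impurity 0.030 M; run made earlier
- ash: nucleophile 1.1 equiv; free base 0.60 equiv; protic impurity 0.030 M; run made earlier
- birch: nucleophile 1.1 equiv; free base 0.76 equiv; protic impurity 0.030 M; run made earlier
- south: nucleophile 1.10 equiv; free base 0.500 equiv; protic impurity 0.0300 M; time 2.5 h
- south-west: nucleophile 1.10 equiv; free base 0.750 equiv; protic impurity 0.0300 M; time 2.5 h

- alder (time / h: electrophile / %, target / %): 0.200: 82.0, 15.8; 0.417: 72.0, 23.1; 0.667: 64.3, 26.7; 1.33: 52.1, 27.9; 2.50: 42.9, 23.1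
- ash (time / h: electrophile / %, target / %): 0.500: 68.7, 24.2; 1.00: 57.4, 28.2; 1.50: 50.4, 27.6; 2.00: 45.7, 24.8; 2.50: 42.0, 22.9
- birch (time / h: electrophile / %, target / %): 0.200: 82.6, 15.8; 0.417: 71.9, 23.0; 0.667: 64.1, 26.4; 1.33: 52.3, 27.3; 2.50: 42.0, 22.6

(each reading ± 0.3 percentage points)

1. part of the electrophile that has reacted at the end, south
2. part of the electrophile that has reacted at the end, south-west
3. what raising the equivalents of free base from its lowest to its highest value here does to the part of the electrophile that has reacted (changes below 5 percentage points count as none) (no change / it falls / it rises)



- Reckon the running half-life, the time in which electrophile would halve at the fractional fall seen between two readings. From 0.200 h to 0.417 h, alder and birch taken together give 1.12 h.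
- Next, watch target turn. In ash it reads 28.2% at 1.00 h, then declines while electrophile is still falling.
- Later, from 1.33 h to 2.50 h, the same two runs give the late half-life τ 3.92 h, longer than the early one.
- At 2.50 h, alder and birch differ by 0.9 percentage points in electrophile, below the margin. My own reckoning takes the mean of the three runs, so I expect 57.7% reacted in each new flask.
- The forecast gives 57.6% for south and 57.8% for south-west, with no change: “the rate appears zero-order in free base over this range”.
- The simulation gives 57.7% for south and 57.7% for south-west, and the trend is no change: from the lowest to the highest free base, the part reacted moves 0.041 points. The forecast stands.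

    acid set free + free base ⇌ salt of the base, settled at all times (K = 22.0 M⁻¹)
    electrophile + nucleophile → acid set free + target (k = 0.00310 M⁻¹ s⁻¹)
    electrophile + target → side product A (k = 0.00140 M⁻¹ s⁻¹)
    nucleophile + protic impurity → quenched reagent (k = 0.0130 M⁻¹ s⁻¹)
    nucleophile + acid set free ⇌ protonated nucleophile, settled at all times (K = 44000 M⁻¹)
    acid set free + target → side product B (k = 0.0220 M⁻¹ s⁻¹)

- In south at 0.276 h, the target-making step alone gives electrophile a half-life of 1.2 h, shorter than the late τ read from alder and birch, and target is made 5.91 times as fast as it is used up, each step taken net. At 2.50 h that ratio in south is 0.236, with 2.5% of the charged nucleophile, the limiting reagent, still free, less than the 42% of electrophile. The answer for south has moved by 5 points at 0.996 equiv or 1.21 equiv of nucleophile, the other amounts and the time held, so weigh that charge with care.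
- Now take south read at 6.0 h. Carrying τ forward from 42.3% electrophile at 2.5 h predicts 22.8%. The simulation gives 29.5%, more than that, so the half-life of south over that stretch, 6.72 h, is longer than τ.

(The earlier runs and the new flask were computed for substances that don't exist; the scatter is artificial.)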